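Compare the two one-way steps that consume Z.Q, and find the concentration of Z at which they run equally fast.

    E ⇌ Q, rate k1*(csat - [Q]) (k1 = 0.017 s⁻¹, csat = 21 mM)
    Z + Q → Z.Q (k2 = 0.041 M⁻¹ s⁻¹)
    Q + Z.Q → Q.Z.Q (k3 = 0.041 M⁻¹ s⁻¹)
    Z + Z.Q → Z.Z.Q (k4 = 0.010 M⁻¹ s⁻¹)
    Z.Q ⇌ G (K5 = 0.49, k5 = 0.0029 s⁻¹)

Z 0.36 M; E 21 mM (held); time 1.5 h

- a species is counted by the Z in it: one Z.Z.Q counts as two
- at the start none of Q is dissolved
- run time (flask): 1.5 h

- alpha: doubling the saturation concentration of E, all else as stated
- eta: doubling the transfer coefficient of step 1, all else as stated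

1. amount of Z.Q at 1.5 h, in percent of the Z charged
2. concentration of Q in solution at 10 min, in percent of saturation
3. the change that raises the amount of Z.Q at 1.5 h, in percent of the Z charged most ("none" if none brings more than 2 percentage points) (alpha / eta / none)
4. amount of Z.Q at 1.5 h, in percent of the Z charged, after eta

Here are the rungs of this flask in order of half-life. The sinks of Z.Q are pseudo-first-order, with the partner held at the stated concentration.

| Event | Half-life | What the flask does |
|---|---|---|
| Q enters from E | 0.680 min | c(Q) rises from zero |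
| Z takes Q | 0.78 min | c(Q) follows c(Z) |
| Z.Q and G relax | 1.31 min | their ratio approaches K5 |
| Z takes Z.Q, as charged | 3.21 min | Z.Q turns into Z.Z.Q |
| Q takes Z.Q, at saturation | 13.4 min | Z.Q turns into Q.Z.Q |

After the first few minutes, c(Z) is the concentration to watch. Step 3 removes Z.Q at k3·c(Q) and step 4 at k4·c(Z), and their ratio is a selectivity factor. With c(Q) taken at saturation, the two match at the crossover concentration of Z, k3·csat/k4 = 86.1 mM. The flask is charged at 4.18 times this value, so I expect Z.Q to go first to Z.Z.Q and later to Q.Z.Q. The run lasts 6.71 half-lives of the last rung, so I expect a low y, but my reckoning gives no figure for it.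

The forecast gives y 3% (range 2.2% to 4%), sat 60%, best none and yb 2.5%. On doubling, it says that this “gives more Q, so the intermediate peaks sooner and is destroyed faster”.

The flask gives y 3.20%, sat 59.7%, best none (alpha −2.8 percentage points, eta −0.5 points) and yb 2.70%.

In this flask, c(Z) is 0.256 M at 0.150 h, above the crossover, and Z.Z.Q (16.3%) leads Q.Z.Q (1.32%). Steps 3 and 4 together are part of the reason that Z.Q stands at 3.20% at the end of this flask: the run without step 3 gives 16.7%, and the run without step 4 gives 15.7%. A neighbour flask, charged with 0.090 M of Z, near the crossover, ends with Z.Z.Q at 31.2% and Q.Z.Q at 59.9% of its own charge.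

(All constants are those of an exercise; what happens was integrated by code.)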